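**Retrosynthetic overview**
1. 20 ⇒ 17 + 12: the inter-ring CH2–C bond and the all-carbon quaternary centre of ring B come from an inverse-electron-demand oxa-Diels–Alder reaction between the 2-methylidene enone of ring A (aza-quinone methide 18) and the enol of ring B; the dihydropyran hemiketal 19 opens in the same flask.
2. 17 ⇒ 16 ⇒ 13 ⇒ 9 (methyl oxidation, Benary C-acylation with the (R)-acid, enaminone formation); 12 ⇒ 9 (O-acylation with the (S)-acid).
3. 9 ⇒ 3 + 6: C-acylation of the (S)-lactic acid dioxolanone enolate anti to tert-butyl, then vinylogous Dieckmann closure with loss of pivaldehyde.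
4. Ring order: the carbocycle of 9 is made once and becomes both ring A and ring B; the pyran ring of the cycloadduct is formed last and opened again.

Assumption: the target is taken exactly as drawn ((R) in the ketone side chain, (S) in the ester), and (R)-2-methylbutanoic acid is bought enantiopure, as are the (S)-acid and (S)-lactic acid.

**Step 1**
Reactants: 1 (S)-lactic acid; 2 pivaldehyde (2,2-dimethylpropanal)
Product: 3 (2S,5S)-2-tert-butyl-5-methyl-1,3-dioxolan-4-one
Conditions: TsOH (cat.), H2SO4 (cat.), pentane, reflux, Dean–Stark; recrystallise from pentane, −78 °C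
Reagents that add atoms: none
Why: Acid-catalysed acetalisation (Seebach self-regeneration-of-stereocentres acetal) keeps the lactic acid centre, which directs the new acetal centre cis (about 4:1), and the cis isomer is obtained pure by cold crystallisation.

**Step 2**
Reactants: 4 methyl 3-oxopentanoate
Product: 5 methyl (2E)-3-methoxypent-2-enoate
Conditions: HC(OMe)3, H2SO4 (cat.), MeOH, rt; then distil
Reagents that add atoms: trimethyl orthoformate, COC(OC)OC
Why: Ketalisation by the orthoester and acid-catalysed loss of MeOH give the conjugated enol ether, the E isomer (OMe trans to the ester, ethyl cis) being the thermodynamic one.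

**Step 3**
Reactants: 5 methyl (2E)-3-methoxypent-2-enoate
Product: 6 (2E)-3-methoxypent-2-enoic acid
Conditions: NaOH, MeOH–H2O, 50 °C; then cold 1 M HCl to pH 3
Reagents that add atoms: sodium hydroxide, [Na+].[OH-]
Why: Ester saponification; the β-methoxy enoate is inert to hydroxide and survives a brief cold acidification.

**Step 4**
Reactants: 6 (2E)-3-methoxypent-2-enoic acid; 3 (2S,5S)-2-tert-butyl-5-methyl-1,3-dioxolan-4-one
Product: 9 (6S)-5,6-dihydroxy-3-methoxy-4,6-dimethylcyclohexa-2,4-dien-1-one, via (2E)-3-methoxypent-2-enoyl chloride 7 (not isolated), via acyl dioxolanone 8 (not isolated)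
Conditions: 6, (COCl)2, DMF (cat.), CH2Cl2, 0 °C → rt, evaporate; 3, LiN(i-Pr)2, THF, −78 °C, then 7; then LiN(SiMe3)2 (2.5 equiv), −78 → −20 °C; AcOH
Reagents that add atoms: none
Why: After acid chloride formation, C-acylation of the Seebach enolate on the face anti to tert-butyl sets the quaternary carbinol centre with retention of the lactic acid configuration, and the γ-carbanion of the β-methoxy enone (which has no α′-hydrogen) then closes the ring on the activated dioxolanone carbonyl (vinylogous Dieckmann condensation), the acetal collapsing to pivaldehyde and the tertiary alkoxide.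

**Step 5**
Reactants: 9 (6S)-5,6-dihydroxy-3-methoxy-4,6-dimethylcyclohexa-2,4-dien-1-one; 10 (2S)-2-methylbutanoic acid
Product: 12 (1S)-6-hydroxy-4-methoxy-1,5-dimethyl-2-oxocyclohexa-3,5-dien-1-yl (2S)-2-methylbutanoate, via (2S)-2-methylbutanoyl chloride 11 (not isolated)
Conditions: 10, (COCl)2, DMF (cat.), CH2Cl2, evaporate; 9, LiN(SiMe3)2 (2.05 equiv), THF, −78 °C, then 11 (1.05 equiv), → −40 °C; AcOH
Reagents that add atoms: none
Why: In the dianion the tertiary alkoxide is far more nucleophilic than the delocalised vinylogous carboxylate (any enol ester formed passes its acyl group to the neighbouring alkoxide), so esterification by the acid chloride gives the tertiary ester without touching either stereocentre.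

**Step 6**
Reactants: 9 (6S)-5,6-dihydroxy-3-methoxy-4,6-dimethylcyclohexa-2,4-dien-1-one
Product: 13 (6R)-5-amino-6-hydroxy-3-methoxy-2,6-dimethylcyclohexa-2,4-dien-1-one
Conditions: NH4OAc (10 equiv), MeOH, 55 °C
Reagents that add atoms: ammonium acetate, CC(=O)[O-].[NH4+]
Why: Enaminone formation by condensation of the vinylogous acid with ammonia is expected at the carbonyl flanked by the unsubstituted CH, the one next to the C-methyl carbon being more hindered; the quaternary centre is untouched (its descriptor changes only through CIP priorities).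

**Step 7**
Reactants: 13 (6R)-5-amino-6-hydroxy-3-methoxy-2,6-dimethylcyclohexa-2,4-dien-1-one; 14 (2R)-2-methylbutanoic acid
Product: 16 (6R)-5-amino-6-hydroxy-3-methoxy-2,6-dimethyl-4-[(2R)-2-methylbutanoyl]cyclohexa-2,4-dien-1-one, via (2R)-2-methylbutanoyl chloride 15 (not isolated)
Conditions: 14, (COCl)2, DMF (cat.), CH2Cl2, evaporate; 13, pyridine, CH2Cl2, −20 → 0 °C
Reagents that add atoms: none
Why: Benary C-acylation of the primary enaminone at its only free nucleophilic carbon (C4) gives the N–H···O=C hydrogen-bonded acyl enaminone, and pyridine at low temperature does not epimerise the α-branched acid chloride.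

**Step 8**
Reactants: 16 (6R)-5-amino-6-hydroxy-3-methoxy-2,6-dimethyl-4-[(2R)-2-methylbutanoyl]cyclohexa-2,4-dien-1-one
Product: 17 (6R)-5-amino-6-hydroxy-3-methoxy-2-(methoxymethyl)-6-methyl-4-[(2R)-2-methylbutanoyl]cyclohexa-2,4-dien-1-one
Conditions: Ag2O (2.5 equiv), TEMPO (20 mol %), MeOH–CH2Cl2 1:3, 0 °C → rt
Reagents that add atoms: methanol, CO
Why: Oxidative dehydrogenation of the electron-rich dienaminone at C2 (C4 is blocked) with loss of a methyl proton gives the aza-quinone methide, which MeOH captures by conjugate addition (oxidative quinone-methide formation); no stereocentre is touched.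

**Step 9**
Reactants: 17 (6R)-5-amino-6-hydroxy-3-methoxy-2-(methoxymethyl)-6-methyl-4-[(2R)-2-methylbutanoyl]cyclohexa-2,4-dien-1-one; 12 (1S)-6-hydroxy-4-methoxy-1,5-dimethyl-2-oxocyclohexa-3,5-dien-1-yl (2S)-2-methylbutanoate
Product: 20 (1R,3R)-3-{[(5R)-4-amino-5-hydroxy-2-methoxy-5-methyl-3-[(2R)-2-methylbutanoyl]-6-oxocyclohexa-1,3-dien-1-yl]methyl}-4-methoxy-1,3-dimethyl-2,6-dioxocyclohex-4-en-1-yl (2S)-2-methylbutanoate, via aza-quinone methide 18 (not isolated), via hemiketal cycloadduct 19 (not isolated)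
Conditions: 12 (1.5 equiv), 4 Å MS, PhMe, 60 °C
Reagents that add atoms: none
Why: Proton transfer from the vinylogous acid 12 expels MeOH from 17 to give heterodiene 18, whose 1-oxadiene (C1=O/C2=CH2) undergoes an inverse-electron-demand oxa-Diels–Alder reaction with the tetrasubstituted enol C5=C6 of 12 on the face anti to the neighbouring acyloxy group, which sets the quaternary centre, and hemiketal 19 then opens and the imine tautomerises to the enaminone.

**Compound list**
1 | (S)-lactic acid | C[C@H](O)C(=O)O | starting material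
2 | pivaldehyde (2,2-dimethylpropanal) | CC(C)(C)C=O | starting material
3 | (2S,5S)-2-tert-butyl-5-methyl-1,3-dioxolan-4-one | C[C@@H]1O[C@H](C(C)(C)C)OC1=O | intermediate
4 | methyl 3-oxopentanoate | CCC(=O)CC(=O)OC | starting material
5 | methyl (2E)-3-methoxypent-2-enoate | CO/C(CC)=C/C(=O)OC | intermediate
6 | (2E)-3-methoxypent-2-enoic acid | CO/C(CC)=C/C(=O)O | intermediate
7 | (2E)-3-methoxypent-2-enoyl chloride | CO/C(CC)=C/C(=O)Cl | intermediate
8 | (2S,5R)-2-tert-butyl-5-[(2E)-3-methoxypent-2-enoyl]-5-methyl-1,3-dioxolan-4-one | C[C@]1(C(=O)/C=C(/OC)CC)O[C@H](C(C)(C)C)OC1=O | intermediate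
9 | (6S)-5,6-dihydroxy-3-methoxy-4,6-dimethylcyclohexa-2,4-dien-1-one (enol form of the 2-hydroxy-1,3-dione) | COC1=CC(=O)[C@@](C)(O)C(O)=C1C | intermediate
10 | (2S)-2-methylbutanoic acid | CC[C@H](C)C(=O)O | starting material
11 | (2S)-2-methylbutanoyl chloride | CC[C@H](C)C(=O)Cl | intermediate
12 | (1S)-6-hydroxy-4-methoxy-1,5-dimethyl-2-oxocyclohexa-3,5-dien-1-yl (2S)-2-methylbutanoate | COC1=CC(=O)[C@@](C)(OC(=O)[C@@H](C)CC)C(O)=C1C | intermediate
13 | (6R)-5-amino-6-hydroxy-3-methoxy-2,6-dimethylcyclohexa-2,4-dien-1-one | COC1=C(C)C(=O)[C@](C)(O)C(N)=C1 | intermediate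
14 | (2R)-2-methylbutanoic acid | CC[C@@H](C)C(=O)O | starting material
15 | (2R)-2-methylbutanoyl chloride | CC[C@@H](C)C(=O)Cl | intermediate
16 | (6R)-5-amino-6-hydroxy-3-methoxy-2,6-dimethyl-4-[(2R)-2-methylbutanoyl]cyclohexa-2,4-dien-1-one | CC[C@@H](C)C(=O)C1=C(N)[C@@](C)(O)C(=O)C(C)=C1OC | intermediate
17 | (6R)-5-amino-6-hydroxy-3-methoxy-2-(methoxymethyl)-6-methyl-4-[(2R)-2-methylbutanoyl]cyclohexa-2,4-dien-1-one | CC[C@@H](C)C(=O)C1=C(N)[C@@](C)(O)C(=O)C(COC)=C1OC | intermediate
18 | (6R)-6-hydroxy-5-imino-3-methoxy-6-methyl-2-methylidene-4-[(2R)-2-methylbutanoyl]cyclohex-3-en-1-one | CC[C@@H](C)C(=O)C1=C(OC)C(=C)C(=O)[C@](C)(O)C1=N | intermediate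
19 | oxa-Diels–Alder adduct of 18 and 12: cis-fused 2-hydroxy-dihydropyran whose ring O is the former C1 carbonyl O of ring A bonded to the former enol carbon C6 of 12 (hemiketal OH cis to the adjacent ring B C-methyl) and whose CH2 is bonded to former C5 of 12; ring A as the 5-imino diene; all other centres as in 20 | CC[C@@H](C)C(=O)C1=C(OC)C2=C(O[C@]3(O)[C@](C)(C2)C(OC)=CC(=O)[C@@]3(C)OC(=O)[C@@H](C)CC)[C@](C)(O)C1=N | intermediate
20 | (1R,3R)-3-{[(5R)-4-amino-5-hydroxy-2-methoxy-5-methyl-3-[(2R)-2-methylbutanoyl]-6-oxocyclohexa-1,3-dien-1-yl]methyl}-4-methoxy-1,3-dimethyl-2,6-dioxocyclohex-4-en-1-yl (2S)-2-methylbutanoate | CC[C@@H](C)C(=O)C1=C(N)[C@@](C)(O)C(=O)C(C[C@@]2(C)C(=O)[C@](C)(OC(=O)[C@@H](C)CC)C(=O)C=C2OC)=C1OC | target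

**Totals and risks**
Total step count: 9. Longest linear sequence: 7 steps (4 → 5 → 6 → 9 → 13 → 16 → 17 → 20).

The three steps most likely to fail:

Step 4 (one-flask C-acylation and vinylogous Dieckmann closure; O-acylation or decomposition of the enolate above −40 °C could intervene). The fallback sets out from ester 5 and dioxolanone 3 and comes back at 9. Ester 5 is reduced with i-Bu2AlH to (2E)-3-methoxypent-2-en-1-ol F1, which MnO2 oxidises to (2E)-3-methoxypent-2-enal F2. Aldol addition of the enolate of 3 (LiN(i-Pr)2, −78 °C, anti to tert-butyl) to F2 gives the β-hydroxy dioxolanone F3 as a mixture of carbinol epimers. Dess–Martin oxidation then gives 8, now isolated and purified, and LiN(SiMe3)2 closes the ring to 9.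

Step 8 (direct oxidation of the C2 methyl; over-oxidation or reaction at nitrogen is possible). The fallback sets out from 16 and comes back at 17. PhSeCl and pyridine at −78 °C selenenylate the nucleophilic C2 to give the 2-methyl-2-(phenylselanyl) imino-enone F4. H2O2 in MeOH–CH2Cl2 at 0 °C converts it into the selenoxide F5, whose syn-elimination toward the methyl group releases 18, and the solvent MeOH adds to give 17.

Step 9 (the heterodiene may attack the unsubstituted C3 of 12 instead of the methyl-bearing C5, or the face syn to the ester). The fallback sets out from 12 (with 17) and comes back at 20. NIS in CH2Cl2 at 0 °C blocks C3 to give (1S)-6-hydroxy-3-iodo-4-methoxy-1,5-dimethyl-2-oxocyclohexa-3,5-dien-1-yl (2S)-2-methylbutanoate F6. Cycloaddition with 18, generated from 17 as in step 9, can then only occur at C5 and passes through the iodo hemiketal cycloadduct F7 to the 5-iodo derivative of 20 F8. Radical deiodination with (Me3Si)3SiH and Et3B/air in toluene at rt gives 20.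

**Further compounds**
F1 | step 4 | (2E)-3-methoxypent-2-en-1-ol | CO/C(CC)=C/CO
F2 | step 4 | (2E)-3-methoxypent-2-enal | CO/C(CC)=C/C=O
F3 | step 4 | (2S,5R)-2-tert-butyl-5-[(2E)-1-hydroxy-3-methoxypent-2-en-1-yl]-5-methyl-1,3-dioxolan-4-one (both carbinol epimers) | C[C@]1(C(O)/C=C(/OC)CC)O[C@H](C(C)(C)C)OC1=O
F4 | step 8 | (6R)-6-hydroxy-5-imino-3-methoxy-2,6-dimethyl-4-[(2R)-2-methylbutanoyl]-2-(phenylselanyl)cyclohex-3-en-1-one (both C2 epimers) | CC[C@@H](C)C(=O)C1=C(OC)C(C)([Se]c2ccccc2)C(=O)[C@](C)(O)C1=N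
F5 | step 8 | Se-oxide of F4 | CC[C@@H](C)C(=O)C1=C(OC)C(C)([Se](=O)c2ccccc2)C(=O)[C@](C)(O)C1=N
F6 | step 9 | (1S)-6-hydroxy-3-iodo-4-methoxy-1,5-dimethyl-2-oxocyclohexa-3,5-dien-1-yl (2S)-2-methylbutanoate | COC1=C(I)C(=O)[C@@](C)(OC(=O)[C@@H](C)CC)C(O)=C1C
F7 | step 9 | iodo analogue of cycloadduct 19 (iodine on the vinylic carbon of ring B) | CC[C@@H](C)C(=O)C1=C(OC)C2=C(O[C@]3(O)[C@](C)(C2)C(OC)=C(I)C(=O)[C@@]3(C)OC(=O)[C@@H](C)CC)[C@](C)(O)C1=N
F8 | step 9 | 5-iodo derivative of 20 (iodine at C5 of the cyclohexenyl ester ring, same configuration at every stereocentre) | CC[C@@H](C)C(=O)C1=C(N)[C@@](C)(O)C(=O)C(C[C@@]2(C)C(=O)[C@](C)(OC(=O)[C@@H](C)CC)C(=O)C(I)=C2OC)=C1OC
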